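| flask | X | G | J | remark | time |
|---|---|---|---|---|---|
| maple | 2 M | 0.56 M | 1 mol% | run made earlier |  |
| alder | 2 M | 0.88 M | 1 mol% | run made earlier |  |
| elm | 1 M | 0.40 M | 1 mol% | run made earlier |  |
| flask | 2.0 M | 0.400 M | 1 mol% |  | 2.5 min |

| run | time / s | L / % | X / % |
|---|---|---|---|
| maple | 10.0 | 2 | 74 |
| maple | 12.0 | 0 | 72 |
| maple | 15.0 | 4 | 69 |
| maple | 25.0 | 5 | 66 |
| maple | 40.0 | 9 | 61 |
| maple | 60.0 | 15 | 55 |
| maple | 90.0 | 20 | 53 |
| alder | 10.0 | 2 | 59 |
| alder | 15.0 | 2 | 53 |
| alder | 25.0 | 6 | 51 |
| alder | 40.0 | 7 | 50 |
| alder | 50.0 | 7 | 45 |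
| alder | 80.0 | 17 | 40 |
| alder | 90.0 | 16 | 39 |
| elm | 10.0 | 2 | 75 |
| elm | 15.0 | 1 | 66 |
| elm | 25.0 | 3 | 61 |
| elm | 50.0 | 2 | 56 |
| elm | 90.0 | 9 | 52 |

(standard deviation of a reading: 1.5 percentage points)

- the average divides the monomer in chains by the number of chains begun, living and dead together
- the numbers in the tables scatter with a standard deviation of 1.5 percentage points
- the earlier runs do not show the number of chains; that part of a forecast is a guess

1. whether the average number of monomer units in a chain (chains begun, living or dead) reaches 30 by 2.5 min (no / yes)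
2. average number of monomer units in a chain (chains begun, living or dead) at 2.5 min

Late in these runs X fell slowly, so I read the table upward from its bottom rows. In maple, X went from 66% at 25.0 s to 53% at 90.0 s, a ratio of 0.803. In alder, with more G but the same J loading, the same span gave 0.765. Given the scatter, I took these as alike, and I assumed that late on X decayed exponentially at a fixed concentration of growing ends. I defined k′, the late first-order decay constant of X (pseudo-first-order), and read it from the maple rows as 0.00337 /s.

The upper rows showed the early loss. The maple G charge was 28.0% of its X, and at 12.0 s X read 72% with L at 0%, so I counted one X lost per G.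

The flask shares the X and J charges of maple, and by that count its G leaves 80.0% of X. My reckoning therefore gave L 31.8% at 2.5 min. If the J charge of 0.0200 M began one chain each, the length is 31.8.

The forecast said yes and 34, higher than mine, using about 0.0038 per second: “The chain count is a guess.”

The flask gave yes and 39.4.

    X + J → E + L (k = 0.0880 /M/s)
    X + E → L + E, rate k2*[E]*[X] (k = 0.220 /M/s)
    G + X → D (k = 0.140 /M/s)
    J → Q (k = 0.0180 /s)

The flask held L at 35.2% and E at 0.0179 M at 2.50 min, less than the 0.0200 M of my count, with Q at 0.00212 M and J at 0%. In the flask the G + X step had half of its turnover up to 2.5 min behind it by 2.63 s, and X to L by 1.13 min, much later. Carried forward, k′ reckoned flask X from 60.2% at 1.25 min to 46.8% at 2.50 min, where the flask held 44.8%. In alder, k′ reckoned X from 51% at 25.0 s to 41.0% at 90.0 s, where the reading was 39%.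

All runs come from a simulation on assumed constants.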